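**Retrosynthetic overview**
1. Target 19 ⇒ in one pot: ring C by 6-endo opening of a (2R,3S)-epoxide by the C8a phenol, and ring A by Diels–Alder benzannulation of diene 16 onto the terminal ynone of 11 (ring A first, then ring C; ring B is bought).
2. 11 ⇒ epoxy morpholine amide 8 + ethynyl Grignard 9; 8 ⇒ (E)-enamide 7 by asymmetric nucleophilic epoxidation (sets both stereocentres: Cα R becomes C3, Cβ S becomes C2 R after inversion).
3. 7 ⇒ aldehyde 5 (Horner–Wadsworth–Emmons) ⇒ 3,5-dibromo-4-hydroxybenzaldehyde 1 + prenylBpin 2 (double coupling, then silylation).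
4. 16 ⇒ methyl acetoacetate 12 + prenyl bromide 13; the C8 prenyl group is fixed before ring A exists, so no regioselective prenylation of a resorcinol is needed.

Abbreviations: prenyl = 3-methylbut-2-en-1-yl; ArTBS = 4-[(tert-butyldimethylsilyl)oxy]-3,5-diprenylphenyl.

Assumption: the target is the (2R,3R)-trans dihydroflavonol as read from the SMILES, and 2, 6 and a THF solution of 9 are bought as catalogue reagents.

**Route**

Step 1
Reactants: 1 3,5-dibromo-4-hydroxybenzaldehyde; 2 4,4,5,5-tetramethyl-2-(3-methylbut-2-en-1-yl)-1,3,2-dioxaborolane (prenylBpin, 2.8 equiv)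
Product: 4 4-hydroxy-3,5-bis(3-methylbut-2-en-1-yl)benzaldehyde, via monoprenyl bromophenol aldehyde 3 (not isolated)
Conditions: Pd(OAc)2 (5 mol %), t-BuXPhos (10 mol %), K3PO4 (5 equiv), MeCN/H2O, 70 °C
Reagents that add atoms: none
Why: Double Suzuki–Miyaura allyl–aryl coupling in which the bulky biaryl di-tert-butylphosphine lets the allyl–palladium intermediate settle as the primary σ-prenyl species before reductive elimination, so the linear prenyl group (not 1,1-dimethylallyl) is delivered to both C–Br positions via 3, while the phenoxide formed under the basic conditions deactivates the para aldehyde toward allylboration.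

Step 2
Reactants: 4 4-hydroxy-3,5-bis(3-methylbut-2-en-1-yl)benzaldehyde
Product: 5 4-[(tert-butyldimethylsilyl)oxy]-3,5-bis(3-methylbut-2-en-1-yl)benzaldehyde
Conditions: TBSCl, imidazole, DMF, 35 °C
Reagents that add atoms: tert-butyldimethylsilyl chloride, CC(C)(C)[Si](C)(C)Cl
Why: Standard imidazole-promoted O-silylation; the hindered aryl silyl ether masks the phenol through the base, peroxide and Grignard steps and is removed by fluoride in the last step.

Step 3
Reactants: 5 4-[(tert-butyldimethylsilyl)oxy]-3,5-bis(3-methylbut-2-en-1-yl)benzaldehyde; 6 diethyl [2-(morpholin-4-yl)-2-oxoethyl]phosphonate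
Product: 7 (E)-3-(ArTBS)-1-(morpholin-4-yl)prop-2-en-1-one
Conditions: NaH, THF, 0 °C to rt
Reagents that add atoms: none
Why: Horner–Wadsworth–Emmons olefination with an amide-stabilised phosphonate gives the (E)-enamide under thermodynamic control and installs a morpholine amide that later serves as an acyl donor.

Step 4
Reactants: 7 (E)-3-(ArTBS)-1-(morpholin-4-yl)prop-2-en-1-one
Product: 8 [(2R,3S)-3-(ArTBS)oxiran-2-yl](morpholin-4-yl)methanone (trans)
Conditions: Sm(O-i-Pr)3/(S)-BINOL/Ph3As=O (10 mol % each), t-BuOOH (decane, 1.5 equiv), 4 Å MS, THF, rt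
Reagents that add atoms: tert-butyl hydroperoxide, CC(C)(C)OO
Why: Lanthanide–BINOL catalysed nucleophilic (Weitz–Scheffer type) epoxidation, in which samarium-bound tert-butyl peroxide adds to the β-carbon of the amide held in the chiral binaphtholate pocket and closes to the trans epoxide, setting C2 (R, the future C3) and C3 (S, the future C2 before inversion); the (S)-ligand is the one expected to give this enantiomer (the (R)-ligand gives the antipode, to be confirmed by chiral HPLC on the first run), and the prenyl alkenes are inert to this non-electrophilic oxidant.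

Step 5
Reactants: 8 [(2R,3S)-3-(ArTBS)oxiran-2-yl](morpholin-4-yl)methanone; 9 ethynylmagnesium bromide (1.5 equiv)
Product: 11 1-[(2R,3S)-3-(ArTBS)oxiran-2-yl]prop-2-yn-1-one, via magnesium hemiaminal alkoxide 10 (not isolated)
Conditions: HC≡CMgBr (0.5 M in THF), THF, −20 °C; inverse quench into AcOH/THF at −78 °C, then pH 7 buffer
Reagents that add atoms: none
Why: Acyl substitution of a morpholine amide (Weinreb-type ketone synthesis), in which the chelated tetrahedral adduct 10 survives until the cold acidic quench so there is no over-addition, the acid protonates morpholine before it can add to the ynone, and the epoxide stereocentres are not touched.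

Step 6
Reactants: 12 methyl acetoacetate (1.5 equiv); 13 1-bromo-3-methylbut-2-ene (prenyl bromide)
Product: 14 methyl 2-acetyl-5-methylhex-4-enoate (racemic)
Conditions: K2CO3, acetone, reflux
Reagents that add atoms: none
Why: Classical acetoacetic ester C-alkylation (SN2 of the stabilised enolate on the primary allylic bromide), with excess 12 suppressing dialkylation.

Step 7
Reactants: 14 methyl 2-acetyl-5-methylhex-4-enoate
Product: 16 1-methoxy-2-(3-methylbut-2-en-1-yl)-1,3-bis(trimethylsilyloxy)buta-1,3-diene, via mono silyl enol ether 15 (not isolated)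
Conditions: Me3SiOTf (2.3 equiv), Et3N (2.6 equiv), Et2O, 0 °C to rt; hexane extraction, Kugelrohr distillation
Reagents that add atoms: trimethylsilyl trifluoromethanesulfonate, C[Si](C)(C)OS(=O)(=O)C(F)(F)F
Why: Silyl triflate/amine enol silylation, in which the ketone enol is silylated first (15) and a second O-silylation at the ester carbonyl with vinylogous deprotonation of the methyl group gives the cross-conjugated Chan-type 1-methoxy-1,3-bis(silyloxy)diene carrying the prenyl group at C2.

Step 8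
Reactants: 11 1-[(2R,3S)-3-(ArTBS)oxiran-2-yl]prop-2-yn-1-one; 16 1-methoxy-2-(3-methylbut-2-en-1-yl)-1,3-bis(trimethylsilyloxy)buta-1,3-diene (1.8 equiv)
Product: 19 (2R,3R)-3,7-dihydroxy-2-[4-hydroxy-3,5-bis(3-methylbut-2-en-1-yl)phenyl]-8-(3-methylbut-2-en-1-yl)-2,3-dihydro-4H-chromen-4-one = CNP0316331.1, via cycloadduct ketal 17 (not isolated), via epoxy triphenol ketone 18 (not isolated)
Conditions: PhMe, 0 to 45 °C, 12 h; then Bu4NF/AcOH (1:1, 5 equiv), THF, 0 °C to rt, same flask
Reagents that add atoms: none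
Why: Proposed new method: the electron-rich diene 16 adds to the terminal ynone of 11 in a regioselective Diels–Alder reaction (diene CH2 terminus to the alkyne CH, ketene-acetal carbon to the acyl-bearing carbon) to give ketal 17, buffered fluoride then collapses the silyl methyl ketal with loss of methanol to aromatise ring A and frees all three phenols to give 18, and the C2' phenol of 18 opens the p-hydroxybenzyl-activated epoxide 6-endo with inversion at the benzylic carbon (S to R) to close ring C trans (also the thermodynamic isomer) while C3 (R) is carried over untouched; the closest known chemistry is the Brassard/Chan diene–alkynone benzannulation to 2,4-dihydroxyaryl ketones combined with the cyclisation of 2'-hydroxychalcone epoxides to trans-dihydroflavonols.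

**Compound list**

1 | 3,5-dibromo-4-hydroxybenzaldehyde | O=Cc1cc(Br)c(O)c(Br)c1 | starting material
2 | 4,4,5,5-tetramethyl-2-(3-methylbut-2-en-1-yl)-1,3,2-dioxaborolane (prenylBpin) | CC(C)=CCB1OC(C)(C)C(C)(C)O1 | starting material
3 | 3-bromo-4-hydroxy-5-(3-methylbut-2-en-1-yl)benzaldehyde | CC(C)=CCc1cc(C=O)cc(Br)c1O | intermediate
4 | 4-hydroxy-3,5-bis(3-methylbut-2-en-1-yl)benzaldehyde | CC(C)=CCc1cc(C=O)cc(CC=C(C)C)c1O | intermediate
5 | 4-[(tert-butyldimethylsilyl)oxy]-3,5-bis(3-methylbut-2-en-1-yl)benzaldehyde | CC(C)=CCc1cc(C=O)cc(CC=C(C)C)c1O[Si](C)(C)C(C)(C)C | intermediate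
6 | diethyl [2-(morpholin-4-yl)-2-oxoethyl]phosphonate | CCOP(=O)(OCC)CC(=O)N1CCOCC1 | starting material
7 | (E)-3-{4-[(tert-butyldimethylsilyl)oxy]-3,5-bis(3-methylbut-2-en-1-yl)phenyl}-1-(morpholin-4-yl)prop-2-en-1-one | CC(C)=CCc1cc(/C=C/C(=O)N2CCOCC2)cc(CC=C(C)C)c1O[Si](C)(C)C(C)(C)C | intermediate
8 | [(2R,3S)-3-{4-[(tert-butyldimethylsilyl)oxy]-3,5-bis(3-methylbut-2-en-1-yl)phenyl}oxiran-2-yl](morpholin-4-yl)methanone | O=C(N1CCOCC1)[C@@H]1O[C@H]1c1cc(CC=C(C)C)c(O[Si](C)(C)C(C)(C)C)c(CC=C(C)C)c1 | intermediate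
9 | ethynylmagnesium bromide | C#C[Mg]Br | starting material
10 | bromomagnesium 1-[(2R,3S)-3-(ArTBS)oxiran-2-yl]-1-(morpholin-4-yl)prop-2-yn-1-olate (tetrahedral adduct, carbinol centre unassigned) | C#CC(O[Mg]Br)(N1CCOCC1)[C@@H]1O[C@H]1c1cc(CC=C(C)C)c(O[Si](C)(C)C(C)(C)C)c(CC=C(C)C)c1 | intermediate
11 | 1-[(2R,3S)-3-{4-[(tert-butyldimethylsilyl)oxy]-3,5-bis(3-methylbut-2-en-1-yl)phenyl}oxiran-2-yl]prop-2-yn-1-one | C#CC(=O)[C@@H]1O[C@H]1c1cc(CC=C(C)C)c(O[Si](C)(C)C(C)(C)C)c(CC=C(C)C)c1 | intermediate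
12 | methyl acetoacetate (methyl 3-oxobutanoate) | CC(=O)CC(=O)OC | starting material
13 | 1-bromo-3-methylbut-2-ene (prenyl bromide) | CC(C)=CCBr | starting material
14 | methyl 2-acetyl-5-methylhex-4-enoate (racemic) | COC(=O)C(CC=C(C)C)C(C)=O | intermediate
15 | methyl 5-methyl-2-[1-(trimethylsilyloxy)ethylidene]hex-4-enoate (alkene geometry unassigned) | COC(=O)C(CC=C(C)C)=C(C)O[Si](C)(C)C | intermediate
16 | 1-methoxy-2-(3-methylbut-2-en-1-yl)-1,3-bis(trimethylsilyloxy)buta-1,3-diene (ketene acetal geometry unassigned) | COC(O[Si](C)(C)C)=C(CC=C(C)C)C(=C)O[Si](C)(C)C | intermediate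
17 | [6-methoxy-5-(3-methylbut-2-en-1-yl)-4,6-bis(trimethylsilyloxy)cyclohexa-1,4-dien-1-yl][(2R,3S)-3-(ArTBS)oxiran-2-yl]methanone (ketal centre unassigned) | COC1(O[Si](C)(C)C)C(CC=C(C)C)=C(O[Si](C)(C)C)CC=C1C(=O)[C@@H]1O[C@H]1c1cc(CC=C(C)C)c(O[Si](C)(C)C(C)(C)C)c(CC=C(C)C)c1 | intermediate
18 | [2,4-dihydroxy-3-(3-methylbut-2-en-1-yl)phenyl][(2R,3S)-3-[4-hydroxy-3,5-bis(3-methylbut-2-en-1-yl)phenyl]oxiran-2-yl]methanone | CC(C)=CCc1c(O)ccc(C(=O)[C@@H]2O[C@H]2c2cc(CC=C(C)C)c(O)c(CC=C(C)C)c2)c1O | intermediate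
19 | (2R,3R)-3,7-dihydroxy-2-[4-hydroxy-3,5-bis(3-methylbut-2-en-1-yl)phenyl]-8-(3-methylbut-2-en-1-yl)-2,3-dihydro-4H-chromen-4-one (CNP0316331.1) | CC(C)=CCc1cc([C@H]2Oc3c(ccc(O)c3CC=C(C)C)C(=O)[C@@H]2O)cc(CC=C(C)C)c1O | target

**Totals**

Total steps: 8 (steps 1–5 build the epoxy ynone, steps 6–7 the diene, step 8 joins them).
Longest linear sequence: 6 (steps 1, 2, 3, 4, 5, 8).

**Three steps most likely to fail, with fallbacks**

Step 8 (one-pot benzannulation and ring C closure). Risks are open-chain Michael adducts instead of cycloaddition, loss of the sensitive epoxide during the thermal stage, and 5-exo closure to an aurone-type product. The fallback brings ring A in intact as an aryllithium instead of building it; it sets out from 8 (using 13 for the prenyl group) and comes back to the route at 19. Commercial 1,3-bis(methoxymethoxy)benzene is lithiated between the two acetal oxygens (n-BuLi, THF, 0 °C) and alkylated with 13 to give 1,3-bis(methoxymethoxy)-2-(3-methylbut-2-en-1-yl)benzene F1. A second directed ortho-lithiation (n-BuLi, TMEDA, THF, −20 °C) gives [2,4-bis(methoxymethoxy)-3-(3-methylbut-2-en-1-yl)phenyl]lithium F2. F2 is acylated by 8 at −78 °C to the protected chalcone epoxide [2,4-bis(methoxymethoxy)-3-(3-methylbut-2-en-1-yl)phenyl][(2R,3S)-3-(ArTBS)oxiran-2-yl]methanone F3. HCl/MeOH (rt to 40 °C) removes both methoxymethyl groups and the freed C2' phenol closes ring C with inversion to (2R,3R)-2-(ArTBS)-3,7-dihydroxy-8-(3-methylbut-2-en-1-yl)-2,3-dihydro-4H-chromen-4-one F4. Bu4NF/AcOH in THF then gives 19.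

Step 5 (terminal epoxy ynone from the amide). Risks are conjugate addition of liberated morpholine to the ynone and magnesium-halide opening of the electron-rich benzylic epoxide. The fallback goes through the aldehyde oxidation level so that no amine is released next to an ynone; it sets out from 8 and comes back at 11. i-Bu2AlH (CH2Cl2, −78 °C) reduces 8 to (2R,3S)-3-(ArTBS)oxirane-2-carbaldehyde F5. Addition of 9 at −78 °C gives 1-[(2S,3S)-3-(ArTBS)oxiran-2-yl]prop-2-yn-1-ol F6 (both carbinol epimers; the epoxide geometry is unchanged and only the descriptor changes with the priorities). Dess–Martin periodinane/NaHCO3 in CH2Cl2 oxidises F6 to 11.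

Step 1 (double linear prenylation of the unprotected dibromophenol aldehyde). Risks are γ-coupling to the 1,1-dimethylallyl isomer, an incomplete second coupling and allylboration of the aldehyde. The fallback removes the regiochemical question by coupling a symmetric allyl group under neutral conditions and making the prenyl groups by metathesis; it sets out from 1 and comes back at 4. Stille coupling of 1 with allyltributylstannane (Pd(PPh3)4, DMF, 90 °C) gives 4-hydroxy-3,5-di(prop-2-en-1-yl)benzaldehyde F7. Cross-metathesis of F7 with excess 2-methylbut-2-ene (second-generation Grubbs catalyst, (H2IMes)(PCy3)Cl2Ru=CHPh, CH2Cl2, 40 °C) converts both allyl groups into prenyl groups and gives 4.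

**Further compounds**

F1 | step 8 | 1,3-bis(methoxymethoxy)-2-(3-methylbut-2-en-1-yl)benzene | COCOc1cccc(OCOC)c1CC=C(C)C
F2 | step 8 | [2,4-bis(methoxymethoxy)-3-(3-methylbut-2-en-1-yl)phenyl]lithium | [Li]c1ccc(OCOC)c(CC=C(C)C)c1OCOC
F3 | step 8 | [2,4-bis(methoxymethoxy)-3-(3-methylbut-2-en-1-yl)phenyl][(2R,3S)-3-{4-[(tert-butyldimethylsilyl)oxy]-3,5-bis(3-methylbut-2-en-1-yl)phenyl}oxiran-2-yl]methanone | COCOc1ccc(C(=O)[C@@H]2O[C@H]2c2cc(CC=C(C)C)c(O[Si](C)(C)C(C)(C)C)c(CC=C(C)C)c2)c(OCOC)c1CC=C(C)C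
F4 | step 8 | (2R,3R)-2-{4-[(tert-butyldimethylsilyl)oxy]-3,5-bis(3-methylbut-2-en-1-yl)phenyl}-3,7-dihydroxy-8-(3-methylbut-2-en-1-yl)-2,3-dihydro-4H-chromen-4-one | CC(C)=CCc1cc([C@H]2Oc3c(ccc(O)c3CC=C(C)C)C(=O)[C@@H]2O)cc(CC=C(C)C)c1O[Si](C)(C)C(C)(C)C
F5 | step 5 | (2R,3S)-3-{4-[(tert-butyldimethylsilyl)oxy]-3,5-bis(3-methylbut-2-en-1-yl)phenyl}oxirane-2-carbaldehyde | O=C[C@@H]1O[C@H]1c1cc(CC=C(C)C)c(O[Si](C)(C)C(C)(C)C)c(CC=C(C)C)c1
F6 | step 5 | 1-[(2S,3S)-3-{4-[(tert-butyldimethylsilyl)oxy]-3,5-bis(3-methylbut-2-en-1-yl)phenyl}oxiran-2-yl]prop-2-yn-1-ol (carbinol epimers) | C#CC(O)[C@@H]1O[C@H]1c1cc(CC=C(C)C)c(O[Si](C)(C)C(C)(C)C)c(CC=C(C)C)c1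
F7 | step 1 | 4-hydroxy-3,5-di(prop-2-en-1-yl)benzaldehyde | C=CCc1cc(C=O)cc(CC=C)c1O
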